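**Plan**
- Retrosynthetic cuts, in order: the ring B side chain is taken back to a formyl group (C8' oxygen from an epoxide, C7'=C8' from an olefination), then the O8–C4' alkyl aryl ether is cut, and last the C1–C7 bond between ring A and the three-carbon chain.
- Enabling feature: the chain C1(ring A)–C7(OH)–C8(O)–C9H2OH carries two threo oxygens on adjacent carbons. It is L-tartaric acid in which one CO2H is replaced by ring A and the other is reduced to C9.
- Forward order: tartrate acetonide half-ester → N-hydroxyphthalimide ester → decarboxylative arylation with the ring A bromide (C1–C7) → C9 reduction and O7/O9 silylene → SNAr on a ring B fluoroaldehyde (O8–C4') → Wittig (C7'=C8'), reduction, epoxidation, hydrogenolysis, desilylation. Both benzene rings are bought; no ring of the target is built.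
- Stereochemistry: C8 is carried over from (R,R)-tartrate. C7 is set in the key step, trans to the C8 substituent on the dioxolane (7S,8S, threo). C8' (S) comes from Sharpless epoxidation with D-(−)-diethyl tartrate.

Key step: step 4

Remark on the chemistry: neolignan numbering is used (ring A C1–C6 with chain C7–C9; ring B C1'–C6' with chain C7'–C9'). The diester 1 is C2-symmetric, so its mono-hydrolysis needs no regiocontrol.

**Step 1**
Reactants: 1 dimethyl (4R,5R)-2,2-dimethyl-1,3-dioxolane-4,5-dicarboxylate (dimethyl 2,3-O-isopropylidene-L-tartrate)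
Product: 2 (4R,5R)-5-(methoxycarbonyl)-2,2-dimethyl-1,3-dioxolane-4-carboxylic acid
Conditions: KOH (1.0 equiv), MeOH, 0 °C → rt; then cold 1 M HCl to pH 3, EtOAc extraction
Reagents that add atoms: potassium hydroxide [K+].[OH-]
Why: Ester saponification (BAc2) with one equivalent of hydroxide should stop at the half-ester because the carboxylate formed first deactivates the neighbouring ester, and either ester of the symmetric diester gives the same acid; the trans dioxolane is the stable arrangement, so the stereocentres are not at risk.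

**Step 2**
Reactants: 2 (4R,5R)-5-(methoxycarbonyl)-2,2-dimethyl-1,3-dioxolane-4-carboxylic acid; 3 N-hydroxyphthalimide
Product: 4 4-(1,3-dioxoisoindolin-2-yl) 5-methyl (4R,5R)-2,2-dimethyl-1,3-dioxolane-4,5-dicarboxylate (the redox-active ester)
Conditions: N,N'-diisopropylcarbodiimide (DIC), DMAP (cat.), CH2Cl2, rt
Reagents that add atoms: none
Why: Steglich-type carbodiimide esterification: DIC activates the acid as an O-acylisourea that the acidic N–OH of 3 intercepts under DMAP catalysis, leaving the acetonide and the methyl ester untouched.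

**Step 3**
Reactants: 5 4-bromo-2,6-dimethoxyphenol
Product: 6 2-(benzyloxy)-5-bromo-1,3-dimethoxybenzene
Conditions: BnBr, K2CO3, DMF, rt
Reagents that add atoms: benzyl bromide BrCc1ccccc1
Why: Williamson ether synthesis (SN2 of the phenoxide on benzyl bromide) installs a phenol protecting group that should survive the reductive, basic and hydride steps ahead and is removed by hydrogenolysis.

**Step 4**
Reactants: 4 4-(1,3-dioxoisoindolin-2-yl) 5-methyl (4R,5R)-2,2-dimethyl-1,3-dioxolane-4,5-dicarboxylate (1.5 equiv); 6 2-(benzyloxy)-5-bromo-1,3-dimethoxybenzene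
Product: 7 methyl (4R,5S)-5-[4-(benzyloxy)-3,5-dimethoxyphenyl]-2,2-dimethyl-1,3-dioxolane-4-carboxylate (trans)
Conditions: NiCl2·glyme (20 mol %), 2,2'-bipyridine (20 mol %), AgNO3 (0.3 equiv, plated on the cathode), NMP, Mg anode, RVC cathode, undivided cell, constant current, rt
Reagents that add atoms: none
Why: One-electron reduction of the phthalimide ester at the silver-coated cathode (or by low-valent nickel) breaks its N–O bond, and loss of CO2 leaves a 1,3-dioxolan-4-yl radical at C7 stabilised by the ring oxygen; zerovalent nickel–bipyridine adds oxidatively to the C–Br bond of 6, the aryl complex of divalent nickel captures the radical, and the trivalent nickel species eliminates reductively to form C1–C7. The closest known reaction type is the nickel-electrocatalytic decarboxylative arylation of redox-active esters with aryl halides, which is established for α-oxy acids including tartrate acetonide esters. No ring is closed. The radical carbon is planar, so C7 is created anew and its configuration is dictated by the untouched C8 stereocentre: bond formation should occur on the dioxolane face opposite the C8 ester, giving the trans (4R,5S) ring, which is the 7S,8S threo arrangement of the target. The step needs trans diastereoselectivity and cross-selectivity over biaryl formation and simple reduction of the radical; the rigid five-membered ring with its adjacent ester should secure the first, and an excess of the cheap ester 4 with current-controlled radical generation the second.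

**Step 5**
Reactants: 7 methyl (4R,5S)-5-[4-(benzyloxy)-3,5-dimethoxyphenyl]-2,2-dimethyl-1,3-dioxolane-4-carboxylate
Product: 8 {(4S,5S)-5-[4-(benzyloxy)-3,5-dimethoxyphenyl]-2,2-dimethyl-1,3-dioxolan-4-yl}methanol
Conditions: LiBH4, THF, 0 °C → rt
Reagents that add atoms: none
Why: Chemoselective hydride reduction of the α-alkoxy methyl ester to the C9 primary alcohol; acetonide and benzyl ether are inert, and C8 cannot be lost because the trans dioxolane is the thermodynamic isomer (the descriptor at C8 changes from R to S only through the priority change).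

**Step 6**
Reactants: 8 {(4S,5S)-5-[4-(benzyloxy)-3,5-dimethoxyphenyl]-2,2-dimethyl-1,3-dioxolan-4-yl}methanol
Product: 9 (1S,2S)-1-[4-(benzyloxy)-3,5-dimethoxyphenyl]propane-1,2,3-triol
Conditions: AcOH/H2O (4:1), 40 °C
Reagents that add atoms: none
Why: Acid-catalysed acetal hydrolysis: dilute acetic acid ionises the isopropylidene acetal carbon far more readily than the benzylic C7–O bond, so the threo triol should be released with C7 and C8 intact.

**Step 7**
Reactants: 9 (1S,2S)-1-[4-(benzyloxy)-3,5-dimethoxyphenyl]propane-1,2,3-triol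
Product: 10 (4S,5S)-4-[4-(benzyloxy)-3,5-dimethoxyphenyl]-2,2-di-tert-butyl-1,3,2-dioxasilinan-5-ol (O7,O9-silylene, free O8–H)
Conditions: t-Bu2Si(OTf)2 (1.05 equiv), 2,6-lutidine, CH2Cl2/DMF, −40 → 0 °C
Reagents that add atoms: di-tert-butylsilyl bis(trifluoromethanesulfonate) CC(C)(C)[Si](OS(=O)(=O)C(F)(F)F)(OS(=O)(=O)C(F)(F)F)C(C)(C)C
Why: Cyclic silylene formation: the primary O9–H reacts first and the ring then closes on O7 to the six-membered 1,3,2-dioxasilinane, which is favoured over the strained five-membered dioxasilolanes (these hydrolyse on aqueous work-up and return triol), so O8–H is left as the only free hydroxyl and no stereocentre is touched.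

**Step 8**
Reactants: 10 (4S,5S)-4-[4-(benzyloxy)-3,5-dimethoxyphenyl]-2,2-di-tert-butyl-1,3,2-dioxasilinan-5-ol; 11 4-fluoro-3,5-dimethoxybenzaldehyde
Product: 12 4-({(4S,5S)-4-[4-(benzyloxy)-3,5-dimethoxyphenyl]-2,2-di-tert-butyl-1,3,2-dioxasilinan-5-yl}oxy)-3,5-dimethoxybenzaldehyde
Conditions: NaH (1.05 equiv), DMF, 0 °C; then 11, 0 °C → rt
Reagents that add atoms: none
Why: Nucleophilic aromatic substitution by addition–elimination (SNAr): the preformed sodium alkoxide of O8 attacks C4' para to the formyl group, which stabilises the Meisenheimer intermediate, and fluoride leaves as insoluble NaF; the C8–O bond is never broken, so C8 keeps its configuration, and the six-membered silylene should hold O7 and O9 as it does in O-alkylations of 3',5'-O-silylene nucleosides.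

**Step 9**
Reactants: 12 4-({(4S,5S)-4-[4-(benzyloxy)-3,5-dimethoxyphenyl]-2,2-di-tert-butyl-1,3,2-dioxasilinan-5-yl}oxy)-3,5-dimethoxybenzaldehyde
Product: 13 ethyl (2E)-3-[4-({(4S,5S)-4-[4-(benzyloxy)-3,5-dimethoxyphenyl]-2,2-di-tert-butyl-1,3,2-dioxasilinan-5-yl}oxy)-3,5-dimethoxyphenyl]prop-2-enoate
Conditions: Ph3P=CHCO2Et, toluene, 80 °C
Reagents that add atoms: ethyl (triphenylphosphoranylidene)acetate CCOC(=O)C=P(c1ccccc1)(c1ccccc1)c1ccccc1
Why: Wittig olefination with a stabilised ylide, which should give the E cinnamate and adds C8' and C9'; silylene and benzyl ether are inert.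

**Step 10**
Reactants: 13 ethyl (2E)-3-[4-({(4S,5S)-4-[4-(benzyloxy)-3,5-dimethoxyphenyl]-2,2-di-tert-butyl-1,3,2-dioxasilinan-5-yl}oxy)-3,5-dimethoxyphenyl]prop-2-enoate
Product: 14 (2E)-3-[4-({(4S,5S)-4-[4-(benzyloxy)-3,5-dimethoxyphenyl]-2,2-di-tert-butyl-1,3,2-dioxasilinan-5-yl}oxy)-3,5-dimethoxyphenyl]prop-2-en-1-ol
Conditions: i-Bu2AlH (DIBAL-H), CH2Cl2, −78 °C; aq. potassium sodium tartrate work-up
Reagents that add atoms: none
Why: 1,2-Reduction of the α,β-unsaturated ester with DIBAL-H at low temperature should give the E allylic alcohol without conjugate reduction or Si–O cleavage.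

**Step 11**
Reactants: 14 (2E)-3-[4-({(4S,5S)-4-[4-(benzyloxy)-3,5-dimethoxyphenyl]-2,2-di-tert-butyl-1,3,2-dioxasilinan-5-yl}oxy)-3,5-dimethoxyphenyl]prop-2-en-1-ol
Product: 15 {(2R,3R)-3-[4-({(4S,5S)-4-[4-(benzyloxy)-3,5-dimethoxyphenyl]-2,2-di-tert-butyl-1,3,2-dioxasilinan-5-yl}oxy)-3,5-dimethoxyphenyl]oxiran-2-yl}methanol
Conditions: Ti(OiPr)4 (10 mol %), D-(−)-diethyl tartrate (12 mol %), t-BuOOH, 4 Å MS, CH2Cl2, −20 °C
Reagents that add atoms: tert-butyl hydroperoxide CC(C)(C)OO
Why: Katsuki–Sharpless asymmetric epoxidation of an E allylic alcohol: the titanium–D-(−)-tartrate complex delivers oxygen to the alkene face that gives the 2R,3R epoxy alcohol, fixing the C8' oxygen in the sense that becomes 8'S once C7' is reduced, and catalytic titanium with molecular sieves keeps the Lewis acidity low for the benzylic epoxide.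

**Step 12**
Reactants: 15 {(2R,3R)-3-[4-({(4S,5S)-4-[4-(benzyloxy)-3,5-dimethoxyphenyl]-2,2-di-tert-butyl-1,3,2-dioxasilinan-5-yl}oxy)-3,5-dimethoxyphenyl]oxiran-2-yl}methanol
Product: 17 (2S)-3-[4-({(4S,5S)-2,2-di-tert-butyl-4-(4-hydroxy-3,5-dimethoxyphenyl)-1,3,2-dioxasilinan-5-yl}oxy)-3,5-dimethoxyphenyl]propane-1,2-diol, via O-benzyl diol 16 (not isolated)
Conditions: H2 (1 atm), Pd/C (10 %), EtOAc, rt
Reagents that add atoms: none
Why: Heterogeneous catalytic hydrogenolysis: palladium should cleave the strained benzylic C7'–O bond of the aryl epoxide regioselectively, leaving the C8' carbinol centre untouched as the S 1,2-diol, and then the phenolic benzyl ether, while the benzylic O7–Si ether and the alkyl aryl ether are expected to be inert under neutral conditions.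

**Step 13**
Reactants: 17 (2S)-3-[4-({(4S,5S)-2,2-di-tert-butyl-4-(4-hydroxy-3,5-dimethoxyphenyl)-1,3,2-dioxasilinan-5-yl}oxy)-3,5-dimethoxyphenyl]propane-1,2-diol
Product: 18 (1S,2S)-2-{4-[(2S)-2,3-dihydroxypropyl]-2,6-dimethoxyphenoxy}-1-(4-hydroxy-3,5-dimethoxyphenyl)propane-1,3-diol (CNP0229130.2)
Conditions: HF·pyridine, pyridine, THF, 0 °C → rt
Reagents that add atoms: none
Why: Fluoride-induced Si–O cleavage (desilylation) of the silylene under buffered, nearly neutral conditions should free O7–H and O9–H while sparing the p-hydroxybenzylic alcohol and the aryl ether, with no stereocentre touched.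

**Compound list**
1 | dimethyl (4R,5R)-2,2-dimethyl-1,3-dioxolane-4,5-dicarboxylate (dimethyl 2,3-O-isopropylidene-L-tartrate) | COC(=O)[C@@H]1OC(C)(C)O[C@H]1C(=O)OC | starting material
2 | (4R,5R)-5-(methoxycarbonyl)-2,2-dimethyl-1,3-dioxolane-4-carboxylic acid | COC(=O)[C@@H]1OC(C)(C)O[C@H]1C(=O)O | intermediate
3 | N-hydroxyphthalimide | O=C1c2ccccc2C(=O)N1O | starting material
4 | 4-(1,3-dioxoisoindolin-2-yl) 5-methyl (4R,5R)-2,2-dimethyl-1,3-dioxolane-4,5-dicarboxylate | COC(=O)[C@@H]1OC(C)(C)O[C@H]1C(=O)ON1C(=O)c2ccccc2C1=O | intermediate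
5 | 4-bromo-2,6-dimethoxyphenol | COc1cc(Br)cc(OC)c1O | starting material
6 | 2-(benzyloxy)-5-bromo-1,3-dimethoxybenzene | COc1cc(Br)cc(OC)c1OCc1ccccc1 | intermediate
7 | methyl (4R,5S)-5-[4-(benzyloxy)-3,5-dimethoxyphenyl]-2,2-dimethyl-1,3-dioxolane-4-carboxylate | COc1cc([C@@H]2OC(C)(C)O[C@H]2C(=O)OC)cc(OC)c1OCc1ccccc1 | intermediate
8 | {(4S,5S)-5-[4-(benzyloxy)-3,5-dimethoxyphenyl]-2,2-dimethyl-1,3-dioxolan-4-yl}methanol | COc1cc([C@@H]2OC(C)(C)O[C@H]2CO)cc(OC)c1OCc1ccccc1 | intermediate
9 | (1S,2S)-1-[4-(benzyloxy)-3,5-dimethoxyphenyl]propane-1,2,3-triol | COc1cc([C@H](O)[C@@H](O)CO)cc(OC)c1OCc1ccccc1 | intermediate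
10 | (4S,5S)-4-[4-(benzyloxy)-3,5-dimethoxyphenyl]-2,2-di-tert-butyl-1,3,2-dioxasilinan-5-ol | COc1cc([C@@H]2O[Si](C(C)(C)C)(C(C)(C)C)OC[C@@H]2O)cc(OC)c1OCc1ccccc1 | intermediate
11 | 4-fluoro-3,5-dimethoxybenzaldehyde | COc1cc(C=O)cc(OC)c1F | starting material
12 | 4-({(4S,5S)-4-[4-(benzyloxy)-3,5-dimethoxyphenyl]-2,2-di-tert-butyl-1,3,2-dioxasilinan-5-yl}oxy)-3,5-dimethoxybenzaldehyde | COc1cc([C@@H]2O[Si](C(C)(C)C)(C(C)(C)C)OC[C@@H]2Oc3c(OC)cc(C=O)cc3OC)cc(OC)c1OCc1ccccc1 | intermediate
13 | ethyl (2E)-3-[4-({(4S,5S)-4-[4-(benzyloxy)-3,5-dimethoxyphenyl]-2,2-di-tert-butyl-1,3,2-dioxasilinan-5-yl}oxy)-3,5-dimethoxyphenyl]prop-2-enoate | COc1cc([C@@H]2O[Si](C(C)(C)C)(C(C)(C)C)OC[C@@H]2Oc3c(OC)cc(/C=C/C(=O)OCC)cc3OC)cc(OC)c1OCc1ccccc1 | intermediate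
14 | (2E)-3-[4-({(4S,5S)-4-[4-(benzyloxy)-3,5-dimethoxyphenyl]-2,2-di-tert-butyl-1,3,2-dioxasilinan-5-yl}oxy)-3,5-dimethoxyphenyl]prop-2-en-1-ol | COc1cc([C@@H]2O[Si](C(C)(C)C)(C(C)(C)C)OC[C@@H]2Oc3c(OC)cc(/C=C/CO)cc3OC)cc(OC)c1OCc1ccccc1 | intermediate
15 | {(2R,3R)-3-[4-({(4S,5S)-4-[4-(benzyloxy)-3,5-dimethoxyphenyl]-2,2-di-tert-butyl-1,3,2-dioxasilinan-5-yl}oxy)-3,5-dimethoxyphenyl]oxiran-2-yl}methanol | COc1cc([C@@H]2O[Si](C(C)(C)C)(C(C)(C)C)OC[C@@H]2Oc3c(OC)cc([C@H]4O[C@@H]4CO)cc3OC)cc(OC)c1OCc1ccccc1 | intermediate
16 | (2S)-3-[4-({(4S,5S)-4-[4-(benzyloxy)-3,5-dimethoxyphenyl]-2,2-di-tert-butyl-1,3,2-dioxasilinan-5-yl}oxy)-3,5-dimethoxyphenyl]propane-1,2-diol (O-benzyl diol formed in the flask) | COc1cc([C@@H]2O[Si](C(C)(C)C)(C(C)(C)C)OC[C@@H]2Oc3c(OC)cc(C[C@H](O)CO)cc3OC)cc(OC)c1OCc1ccccc1 | intermediate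
17 | (2S)-3-[4-({(4S,5S)-2,2-di-tert-butyl-4-(4-hydroxy-3,5-dimethoxyphenyl)-1,3,2-dioxasilinan-5-yl}oxy)-3,5-dimethoxyphenyl]propane-1,2-diol | COc1cc([C@@H]2O[Si](C(C)(C)C)(C(C)(C)C)OC[C@@H]2Oc3c(OC)cc(C[C@H](O)CO)cc3OC)cc(OC)c1O | intermediate
18 | (1S,2S)-2-{4-[(2S)-2,3-dihydroxypropyl]-2,6-dimethoxyphenoxy}-1-(4-hydroxy-3,5-dimethoxyphenyl)propane-1,3-diol | COc1cc([C@H](O)[C@H](CO)Oc2c(OC)cc(C[C@H](O)CO)cc2OC)cc(OC)c1O | target

**Step count**
Total: 13 steps. Longest linear sequence: 12 steps (1 → 2 → 4 → 7 → 8 → 9 → 10 → 12 → 13 → 14 → 15 → 17 → 18); the benzylation of 5 (step 3) is a one-step side branch.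

**Steps most likely to fail**

Step 8 (aryl ether by SNAr). Addition of the hindered secondary alkoxide to a fluoroarene that is flanked by two methoxy groups and activated only by a para formyl group may be too slow. Reversible hemiacetal formation at the aldehyde, base-induced migration of the silylene onto O8 with arylation at the primary O9, or attack of fluoride on silicon could then take over. Fallback: starting from 10, the ether would be made by palladium-catalysed Buchwald–Hartwig-type C–O coupling with commercial 4-bromo-3,5-dimethoxybenzaldehyde ([(allyl)PdCl]2, RockPhos, Cs2CO3, toluene, 90 °C). Here the C4'–O8 bond forms by reductive elimination from an aryl alkoxide complex of divalent palladium instead of through a Meisenheimer adduct, so no ring activation is needed and the two ortho substituents favour the elimination. C8 is again untouched. The fallback returns to the route at 12 and makes no new compound.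

Step 4 (key decarboxylative arylation). Oxidative addition of the fairly electron-rich bromide 6 to low-valent nickel may lag behind cathodic radical generation. The dioxolanyl radical would then be lost by hydrogen abstraction or dimerisation, 6 could homocouple to the biaryl, and the trans preference could erode if the cell warms. Fallback: starting from 6 and 4, a decarboxylative Negishi-type arylation would be used. Bromine–lithium exchange on 6 (n-BuLi, THF, −78 °C) and transmetalation with ZnCl2 would give [4-(benzyloxy)-3,5-dimethoxyphenyl]zinc chloride F1. This is coupled with the same ester 4 under NiCl2·glyme and 4,4'-di-tert-butyl-2,2'-bipyridine in THF/DMF at rt. The aryl group then reaches nickel by transmetalation rather than by oxidative addition, the same C7 radical is formed from 4 and captured trans to the C8 ester, and the sequence returns at 7.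

Step 11 (asymmetric epoxidation). The electron-rich benzylic epoxide may be opened by isopropanol or hydroperoxide under titanium Lewis acidity, or face selection may be incomplete on this bulky cinnamyl alcohol. Fallback: starting from 14, a Shi epoxidation with the D-fructose-derived ketone would be used (Oxone (2KHSO5·KHSO4·K2SO4), K2CO3, MeCN/dimethoxymethane/aqueous buffer at about pH 10.5, 0 °C). A chiral dioxirane transfers oxygen in a metal-free, basic medium in which the epoxide is not ionised, and this ketone enantiomer gives (R,R)-epoxides from E alkenes. The crude product would be taken directly into the hydrogenolysis; the fallback returns at 15 and makes no new compound.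

**Further compounds**
F0 | step 8 | none | none
F1 | step 4 | [4-(benzyloxy)-3,5-dimethoxyphenyl]zinc chloride | COc1cc([Zn]Cl)cc(OC)c1OCc1ccccc1
F0 | step 11 | none | none
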